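**Assumption:** Hanultarin is taken exactly as drawn, the (2R,3R) mono-(E)-ferulate of (−)-secoisolariciresinol. Compounds 1, 2, 4, 8, 9 and immobilised lipases are treated as commercial.

## Retrosynthetic overview

1. Hanultarin ⇒ ester C–O bond, made last: lipase-mediated mono-feruloylation of unprotected, C2-symmetric (−)-secoisolariciresinol. The two CH2OH groups are homotopic, so breaking the symmetry can give only one monoester.
2. (−)-Secoisolariciresinol ⇒ one global hydride cleavage of a C2-symmetric bis(N-acyloxazolidinone) carrying aryl pivalates.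
3. Bis-imide ⇒ C8–C8′ bond by oxidative enolate homocoupling of two identical dihydroferuloyl imides; both stereocentres are set here by the (S)-Evans auxiliary.
4. All three C6–C3 units are ferulic-acid derived: dihydroferulic acid twice, ferulic acid once.
5. No rings are formed; the three arene rings are carried intact throughout.

## Route

**Step 1**
Reactants: 1, 3-(4-hydroxy-3-methoxyphenyl)propanoic acid (dihydroferulic acid); 2, pivaloyl chloride
Product: 3, 3-[3-methoxy-4-(pivaloyloxy)phenyl]propanoic acid
Conditions: PivCl (1.3 equiv), NaOH (2.3 equiv), H2O/THF, 0 °C; then HCl to pH 2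
Reagents that add atoms: pivaloyl chloride, CC(C)(C)C(Cl)=O
Why: Schotten–Baumann acylation; in water the phenoxide is far more nucleophilic than the carboxylate, so only the phenol is capped, as a base-robust, non-enolisable pivalate.

**Step 2**
Reactants: 3, O-pivaloyl acid; 4, (S)-4-benzyl-1,3-oxazolidin-2-one
Product: 5, (S)-4-benzyl-3-{3-[3-methoxy-4-(pivaloyloxy)phenyl]propanoyl}oxazolidin-2-one
Conditions: PivCl (1.05 equiv), Et3N, THF, −20 °C; then LiCl, 4, rt
Reagents that add atoms: (S)-4-benzyl-2-oxazolidinone, O=C1OC[C@H](Cc2ccccc2)N1
Why: Mixed-anhydride N-acylation of an Evans auxiliary; the oxazolidinone attacks the unhindered acyl carbon of the mixed pivalic anhydride, and the hindered aryl pivalate is inert.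

**Step 3**
Reactants: 5 (2 equiv)
Product: 6, (2R,3R)-2,3-bis[3-methoxy-4-(pivaloyloxy)benzyl]-1,4-bis[(S)-4-benzyl-2-oxooxazolidin-3-yl]butane-1,4-dione
Conditions: LDA (1.1 equiv), THF, −78 °C; then TiCl4 (1.2 equiv), −78 → 0 °C; recrystallise to remove the minor (R,S) diastereomer
Reagents that add atoms: none
Why: Auxiliary-controlled oxidative enolate homocoupling; each chelated Z-enolate forms the new C–C bond on the face anti to the C4-benzyl group (same sense as Evans alkylation), so the (S)-auxiliary gives R at both new centres, and the pivalate (no α-H, hindered) survives LDA at −78 °C.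

**Step 4**
Reactants: 6
Product: 7, (−)-secoisolariciresinol, (2R,3R)-2,3-bis(4-hydroxy-3-methoxybenzyl)butane-1,4-diol
Conditions: LiBH4 (8 equiv), MeOH, THF, 0 → 40 °C; then 1 M NaOH, rt, N2 (cleaves residual ArOPiv); H3O+
Reagents that add atoms: none
Why: Reductive auxiliary removal (exocyclic-selective imide reduction, with the first alkoxide lactonising onto the second imide and the lactone reduced on to the diol) plus pivalate cleavage in one pot; the α-centres are not enolised, so (R,R) is retained.

**Step 5**
Reactants: 8, (E)-ferulic acid; 9, vinyl acetate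
Product: 10, vinyl (E)-ferulate
Conditions: vinyl acetate (excess), Hg(OAc)2 (cat.), H2SO4 (cat.), THF, 40 °C
Reagents that add atoms: vinyl acetate, CC(=O)OC=C
Why: Metal-catalysed transvinylation (vinyl interchange) of the carboxylic acid; the free phenol and the E-alkene are untouched.

**Step 6 (key step)**
Reactants: 7, (−)-secoisolariciresinol; 10, vinyl ferulate (1.2 equiv)
Product: 11, Hanultarin
Conditions: Novozym 435 (immobilised CAL-B; Lipozyme TL IM as alternative), 2-methyl-2-butanol, 4 Å MS, 45 °C; stop at maximum monoester, recover unreacted 7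
Reagents that add atoms: vinyl ferulate, COc1cc(/C=C/C(=O)OC=C)ccc1O
Why: Lipase-catalysed irreversible transesterification; the feruloyl–serine acyl-enzyme transfers only to a primary aliphatic OH (none of the four phenols is acylated), the two CH2OH groups are homotopic so mono-acylation gives a single compound, the bulky monoester is a poorer acceptor than the diol so diester is suppressed, and no stereocentre is touched. This substrate/donor pair is untested, so this is the riskiest step.

## Compound list

1 | 3-(4-hydroxy-3-methoxyphenyl)propanoic acid (dihydroferulic acid) | COc1cc(CCC(=O)O)ccc1O | starting material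
2 | pivaloyl chloride | CC(C)(C)C(Cl)=O | starting material
3 | 3-[3-methoxy-4-(pivaloyloxy)phenyl]propanoic acid | COc1cc(CCC(=O)O)ccc1OC(=O)C(C)(C)C | intermediate
4 | (S)-4-benzyl-1,3-oxazolidin-2-one | O=C1OC[C@H](Cc2ccccc2)N1 | starting material
5 | (S)-4-benzyl-3-{3-[3-methoxy-4-(pivaloyloxy)phenyl]propanoyl}oxazolidin-2-one | COc1cc(CCC(=O)N2[C@@H](Cc3ccccc3)COC2=O)ccc1OC(=O)C(C)(C)C | intermediate
6 | (2R,3R)-2,3-bis[3-methoxy-4-(pivaloyloxy)benzyl]-1,4-bis[(S)-4-benzyl-2-oxooxazolidin-3-yl]butane-1,4-dione | COc1cc(C[C@@H](C(=O)N2[C@@H](Cc3ccccc3)COC2=O)[C@@H](Cc2ccc(OC(=O)C(C)(C)C)c(OC)c2)C(=O)N2[C@@H](Cc3ccccc3)COC2=O)ccc1OC(=O)C(C)(C)C | intermediate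
7 | (−)-secoisolariciresinol, (2R,3R)-2,3-bis(4-hydroxy-3-methoxybenzyl)butane-1,4-diol | COc1cc(C[C@@H](CO)[C@H](CO)Cc2ccc(O)c(OC)c2)ccc1O | intermediate
8 | (E)-ferulic acid | COc1cc(/C=C/C(=O)O)ccc1O | starting material
9 | vinyl acetate | CC(=O)OC=C | starting material
10 | vinyl (E)-ferulate | COc1cc(/C=C/C(=O)OC=C)ccc1O | intermediate
11 | Hanultarin | COc1cc(/C=C/C(=O)OC[C@H](Cc2ccc(O)c(OC)c2)[C@H](CO)Cc2ccc(O)c(OC)c2)ccc1O | target

## Summary

**Total step count:** 6

**Longest linear sequence:** 5 (steps 1 → 2 → 3 → 4 → 6); step 5 is a one-step side branch.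

**Three steps most likely to fail, with fallbacks:**

1. **Step 6.** The lipase may accept the β-branched lignan diol or the feruloyl donor too slowly, or over-acylate. Fallback: switch to a protecting-group-based chemical monoacylation. Run steps 1–4 with TBS ethers instead of pivalates (LiBH4 leaves ArOTBS intact), acylate the mono-sodium alkoxide of the bis-TBS diol with 4-O-TBS-feruloyl chloride, then remove all three silyl groups with TBAF/AcOH.

2. **Step 3.** The oxidative homocoupling may give low yield or poor diastereoselectivity, or the aryl pivalate may be attacked. Fallback: abandon dimerisation and build the diad stepwise. Stobbe condensation of O-benzylvanillin with dimethyl succinate, Rh-catalysed asymmetric hydrogenation of the itaconate half-ester, reduction to the (R)-β-benzyl-γ-butyrolactone, trans-selective enolate alkylation with the benzylic bromide, then LiAlH4 and hydrogenolysis to 7.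

3. **Step 4.** Hydride may attack the endocyclic carbamate carbonyl of the hindered imide, or reduction may be incomplete. Fallback: change from reductive to hydrolytic auxiliary removal. LiOH/H2O2 gives the (R,R)-diacid (pivalates cleaved in the same basic medium), which is then reduced to 7 with BH3·THF.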